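**Compound 38** is the target, (1R,6S,7S,8S)-7-(4-hydroxyphenyl)-1-[(E)-2-(4-hydroxyphenyl)ethenyl]-5-methoxy-8-(4-methoxy-2-oxo-2H-pyran-6-yl)-2-oxabicyclo[4.2.0]oct-4-en-3-one. Ring atoms are numbered C1 (quaternary carbinol), O2, C3 (carbonyl), C4, C5 (methoxy carbon), C6 (fusion CH), C7 (aryl CH), C8 (pyranonyl CH) throughout, also for monocyclic precursors.

## Analysis of the target

- Compound 38 is a cyclobutane (C1, C6, C7, C8) cis-fused through C1 and C6 to a 4-methoxy-5,6-dihydro-2-pyranone (O2, C3, C4, C5).
- All four cyclobutane carbons are stereocentres, (1R,6S,7S,8S). C1 is quaternary and carries O2 and an E-4-hydroxystyryl group, C7 a 4-hydroxyphenyl group and C8 a 4-methoxy-2-pyranon-6-yl group.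
- O2 and C5 lie on one face of the four-membered ring, and the C7 aryl group lies on that same face. The substituents on C6 and C7 are therefore cis, which is the less stable arrangement. The C8 pyranonyl group is on the other face, trans to the aryl and cis to the styryl group.
- The C1–O2 bond is tertiary, allylic and, through the styrene, para-hydroxybenzylic. It can ionise under acid and can be expelled from a phenoxide as an extended quinone methide.
- The enol ether lactone and the methoxypyranone are electrophilic, and C8–H sits next to the pyranone and β to the C1 acyloxy group, so strong base is excluded late in the route.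
- The molecule is formally an unsymmetrical head-to-tail [2+2] dimer of two styrylpyranones. A direct cycloaddition would control neither regiochemistry, nor the cis/trans pattern, nor the absolute configuration.
- The strategy rests on one feature: C1 is a tertiary alkenyl carbinol whose oxygen is acylated by C3, the end of the three-carbon chain on the neighbouring C6. C1 can therefore be a ketone carbon, and the C1–styryl and O2–C3 bonds can be made in one operation.

## Retrosynthetic reasoning

**Pyranone on C8 (38 ← 37 ← 34 ← 33 ← 29 + 32).** The phenols are unmasked last from bis-silyl ether 37. The pyranone is cut between its ring oxygen and C2' (cyclisation of acylketene 35, released from keto dioxinone 34) and between C5' and C6' (vinylogous aldol of aldehyde 29 with silyl dienol ether 32, then oxidation of adduct 33). The cut is made here because a pyranone carbonyl and an acidic C8–H could not pass through an organometallic addition. C8 then needs only a one-carbon arm, alcohol 28.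

**Enol ether C4=C5 (28 ← 26).** The methoxy enol ether is traced to the C5 dimethyl ketal of lactone 26, by loss of one methoxy group and a C4 proton together with removal of the silyl group on the C8 arm. Carrying C5 as a ketal keeps C6 from ever being a 1,3-dicarbonyl carbon.

**Key disconnection (26 ← 18 + 22).** The C1–styryl bond and the O2–C3 bond are cut together. This leads to cyclobutanone 18, which carries the ketal ester chain on C6, and to E-styryl bromide 22. The forward reaction has to add the styryl group to one face of the ketone and let the alkoxide close on the ester. Cutting here removes the quaternary centre, one ring and the whole styryl unit at once.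

**C8 arm (18 ← 17 ← 15).** The C8–CH2O bond is cut. Forward, the kinetic enolate 16 of ketone 15 takes up a one-carbon electrophile trans to the neighbouring aryl group, and alcohol 17 is silylated. The small triethylsilyl group keeps the face of later attack open and is removable by mild acid beside aryl triisopropylsilyl ethers.

**Cis hydrogens on C6 and C7 (15 ← 14 ← 13 ← 12).** The two cis hydrogens are removed to give cyclobutenone 12, which has no stereocentre. Forward, an enantioselective carbonyl reduction gives cyclobutenol 13, its hydroxyl group directs syn hydrogenation to give 14, and oxidation returns the ketone. The temporary carbinol centre thus sets both the cis relation and the absolute configuration.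

**Four-membered ring (12 ← 11 ← 8 + 10).** C1–C6 and C7–C8 are cut. Dichloroketene 10, from trichloroacetyl chloride 9, adds to alkyne 8 with the carbonyl carbon bonding to the alkyne carbon remote from the aryl group. Reductive dechlorination of 11 gives 12. Nothing stereochemical is at stake in the ring-forming step.

**Alkyne 8 (8 ← 2 + 7; 7 ← 6 ← 5 ← 3 + 4; 2 ← 1).** The aryl–alkyne bond is cut to aryl iodide 2 (from 4-iodophenol 1) and terminal alkyne 7. Alkyne 7 comes from keto ester 5, made by acylation of bis(trimethylsilyl)acetylene 3 with methyl 3-chloro-3-oxopropanoate 4, through ketal 6. The complete C3–C5 chain of the lactone is thus in place before the ring exists.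

**Styryl bromide (22 ← 21 ← 19).** The bromide is traced to silyl-protected acid 21 by decarboxylative bromination, and to 4-hydroxycinnamic acid 19.

## Alternatives that were turned down

Alternative 1: The C1–C6 bond is disconnected and the whole four-membered ring is traced to a flat 2-pyranone A1. In the forward key step, irradiation near 300 nm causes a 4π electrocyclisation that joins pyranone C3 to C6 and gives the bicyclic β-lactone A2. The quaternary oxygen-bearing carbon (future C1) and the future C6 are then cis by necessity.
- For: one step from an achiral heteroaromatic builds the ring, the quaternary carbinol and the cis fusion, with no addition to a hindered ketone. On this point it is stronger than the chosen route, which needs eleven linear steps to reach cyclobutanone 18.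
- Against: A2 is racemic, with no handle for absolute control. It is a strained β-lactone fused to a cyclobutene and is prone to decarboxylation and thermal reversion, and the excited pyranone can also open to a ketene.
- Against, after the key step: the one-carbon arm on C1 must be oxidised and olefinated to the styryl group. The β-lactone must be opened by an ester enolate although it has an acidic α-hydrogen that invites enolisation and β-elimination.
- Comparison: the chosen strategy gives reagent-controlled absolute configuration and brings in the styryl group intact in the step that closes the lactone.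

Alternative 2: C1–C6 and C7–C8 are disconnected so that the cyclobutanone arises in one [2+2] step. Forward, amide A3 (with the auxiliary enantiomer that delivers the required ring configuration) is activated to a keteniminium ion that adds to Z-alkene A4. Hydrolysis gives cyclobutanone A5, with the cis C6/C7 relation copied from the alkene and the C8 arm trans to the aryl group.
- For: it is the shortest conceivable access to a cyclobutanone with three ring stereocentres and is fully convergent. In step count to the ketone it clearly beats the chosen route.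
- Against: keteniminium additions to aryl alkenes go stepwise through a benzylic cation. With a para-oxygenated arene this cation can rotate before closure, so the Z geometry is not reliably transferred.
- Against: asymmetric induction from a pyrrolidine auxiliary with an acyclic 1,2-disubstituted alkene is the least dependable element.
- Against: A5 carries C6 only as a silyloxymethyl arm. Elaborating it to the keto ester chain passes through a carbonyl β to the ring ketone, which epimerises C6, or must wait until after the styryl addition and then costs five or six further operations.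
- Comparison: the chosen strategy spends more steps early, but installs the complete C6 chain at the alkyne stage, takes the cis relation from a stereospecific syn hydrogenation and lets the lactone close in the addition step itself.

Alternative 3: C6–C7 is disconnected and the cyclobutane is traced to pyrrolidine A6, in which nitrogen bridges C6 and C7. Forward, N-amination with a hypervalent iodine oxidant and an ammonia surrogate gives a 1,1-diazene. This loses nitrogen, and the 1,4-biradical collapses to cyclobutane A7.
- For: the azomethine ylide cycloaddition leading to A6 belongs to a very well developed class of enantioselective reactions. All four stereocentres, including quaternary C1, are set on a five-membered ring, and the C1 acetate and C6 ester are placed for a Dieckmann-type lactone closure. In setting the quaternary centre without a diastereoselective carbonyl addition it is stronger than the chosen route.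
- Against: the biradical is benzylic and para-oxygenated at C7 and ester-stabilised at C6. Ring closure therefore competes with bond rotation (loss of the cis C6/C7 relation) and with β-scission to two alkenes.
- Against: the oxidant must spare an electron-rich styrene, and the dipolarophile needed for A6 is a poorly reactive trisubstituted enol acetate. The later Dieckmann step needs strong base beside an epimerisable C6 ester.
- Comparison: the chosen strategy forms the ring in a step with no stereochemistry at stake and then adds the stereocentres one at a time by polar, face-selective reactions.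

Key step: step 15

Assumption: the oxazaborolidine reduction of enone 12 is taken to follow the usual model, with the substituted alkene carbon as the large group. If the sense proved opposite, the enantiomeric catalyst would be used.

## Route

Step 1
Reactants: 1 4-iodophenol
Product: 2 (4-iodophenoxy)triisopropylsilane
Conditions: TIPSCl, imidazole, DMF, rt
Reagents that add atoms: chlorotriisopropylsilane, CC(C)[Si](Cl)(C(C)C)C(C)C
Why: Standard O-silylation of a phenol; the triisopropylsilyl ether is chosen because it should survive carbonate bases, organometallics and mild acid and still leave with buffered fluoride.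

Step 2
Reactants: 3 bis(trimethylsilyl)acetylene; 4 methyl 3-chloro-3-oxopropanoate
Product: 5 methyl 3-oxo-5-(trimethylsilyl)pent-4-ynoate
Conditions: AlCl3, CH2Cl2, 0 °C
Reagents that add atoms: none
Why: Friedel–Crafts-type ipso acylation of an alkynylsilane: the acylium complex attacks the alkyne, the β-silyl cation loses one silyl group, and mono-acylation should stop there because the ynone is deactivated.

Step 3
Reactants: 5 methyl 3-oxo-5-(trimethylsilyl)pent-4-ynoate
Product: 6 methyl 3,3-dimethoxy-5-(trimethylsilyl)pent-4-ynoate
Conditions: HC(OMe)3, MeOH, TsOH·H2O (cat.), rt; Et3N before concentration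
Reagents that add atoms: trimethyl orthoformate, COC(OC)OC; methanol, CO
Why: Acid-catalysed ketalisation with the orthoformate as water scavenger; the electron-poor ynone carbonyl favours the tetrahedral ketal, and neutralising before concentration should prevent cracking to the 3-methoxy enoate.

Step 4
Reactants: 6 methyl 3,3-dimethoxy-5-(trimethylsilyl)pent-4-ynoate
Product: 7 methyl 3,3-dimethoxypent-4-ynoate
Conditions: K2CO3 (cat.), MeOH, 0 °C
Reagents that add atoms: none
Why: Methoxide-mediated protodesilylation of an alkynylsilane; it is fast at 0 °C, where the ester is not enolised, so the β-methoxy groups should not be eliminated.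

Step 5
Reactants: 2 (4-iodophenoxy)triisopropylsilane; 7 methyl 3,3-dimethoxypent-4-ynoate
Product: 8 methyl 3,3-dimethoxy-5-[4-(triisopropylsilyloxy)phenyl]pent-4-ynoate
Conditions: Pd(PPh3)2Cl2 (2 mol%), CuI (4 mol%), Et3N, THF, rt
Reagents that add atoms: none
Why: Sonogashira coupling of an aryl iodide with a terminal alkyne; the propargylic ketal and the aryl silyl ether are inert to the amine base.

Step 6
Reactants: 8 methyl 3,3-dimethoxy-5-[4-(triisopropylsilyloxy)phenyl]pent-4-ynoate; 9 trichloroacetyl chloride
Product: 11 methyl 3-{3,3-dichloro-4-oxo-2-[4-(triisopropylsilyloxy)phenyl]cyclobut-1-en-1-yl}-3,3-dimethoxypropanoate, via dichloroketene 10 (not isolated)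
Conditions: zinc–copper couple, Et2O–DME, rt, slow addition of 9
Reagents that add atoms: none
Why: Ketene–alkyne [2+2] cycloaddition: the alkyne carbon remote from the aryl group attacks the ketene carbonyl carbon while the para-silyloxyphenyl group stabilises the positive charge that the CCl2 carbon then closes, which fixes the regiochemistry; DME ties up zinc dichloride so that the doubly deactivated ketal should survive.

Step 7
Reactants: 11 dichlorocyclobutenone from step 6
Product: 12 methyl 3,3-dimethoxy-3-{4-oxo-2-[4-(triisopropylsilyloxy)phenyl]cyclobut-1-en-1-yl}propanoate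
Conditions: Zn, AcOH, TMEDA, EtOH, 0 °C to rt
Reagents that add atoms: none
Why: Reductive dechlorination of an α,α-dichloro ketone by zinc through zinc enolates; the amine-buffered medium should spare the ketal and the enone double bond.

Step 8
Reactants: 12 cyclobutenone from step 7
Product: 13 methyl 3-{(4R)-4-hydroxy-2-[4-(triisopropylsilyloxy)phenyl]cyclobut-1-en-1-yl}-3,3-dimethoxypropanoate
Conditions: (S)-2-methyl-CBS-oxazaborolidine (20 mol%), catecholborane, toluene, −78 °C
Reagents that add atoms: none
Why: Corey–Bakshi–Shibata 1,2-reduction of an α-substituted cyclic enone; the fully substituted alkene carbon with its quaternary ketal acts as the large group against the ring CH2, so the catalyst should deliver hydride to one face and set the carbinol centre as R.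

Step 9
Reactants: 13 cyclobutenol from step 8
Product: 14 methyl 3-{(1R,2R,4R)-2-hydroxy-4-[4-(triisopropylsilyloxy)phenyl]cyclobutyl}-3,3-dimethoxypropanoate (ketal chain and aryl cis to each other, hydroxyl trans to both)
Conditions: H2 (1 atm), [Ir(cod)(PCy3)(py)]PF6 (5 mol%), CH2Cl2, rt
Reagents that add atoms: none
Why: Hydroxyl-directed hydrogenation of a strained tetrasubstituted alkene: the cationic iridium binds the allylic hydroxyl and adds both hydrogens syn on that face, which sets C6 and C7 cis and relays the carbinol configuration to them; any diastereomer from attack on the other face is separable, so it cannot erode the enantiomeric purity of the later ketone.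

Step 10
Reactants: 14 cyclobutanol from step 9
Product: 15 methyl 3,3-dimethoxy-3-{(1R,2R)-4-oxo-2-[4-(triisopropylsilyloxy)phenyl]cyclobutyl}propanoate (ketal chain and aryl cis)
Conditions: Dess–Martin periodinane, NaHCO3, CH2Cl2, 0 °C
Reagents that add atoms: none
Why: Dess–Martin oxidation under buffered, non-basic conditions; the cis C6 hydrogen is α to one carbonyl only, because C5 is a ketal, and should not epimerise.

Step 11
Reactants: 15 cis-cyclobutanone from step 10
Product: 17 methyl 3-{(1R,2R,3S)-3-(hydroxymethyl)-4-oxo-2-[4-(triisopropylsilyloxy)phenyl]cyclobutyl}-3,3-dimethoxypropanoate, via lithium enolate 16 (not isolated)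
Conditions: LDA, THF, −78 °C; CH2O (gas), −78 °C; AcOH quench at −78 °C
Reagents that add atoms: formaldehyde, C=O
Why: Kinetic deprotonation at the unhindered ring CH2 (C8) and not at the hindered C6 methine, followed by an aldol reaction with monomeric formaldehyde; the electrophile approaches anti to the adjacent aryl group, so the hydroxymethyl group ends up trans to it, which is also the more stable arrangement.

Step 12
Reactants: 17 hydroxymethyl ketone from step 11
Product: 18 methyl 3,3-dimethoxy-3-{(1R,2R,3S)-4-oxo-3-[(triethylsilyloxy)methyl]-2-[4-(triisopropylsilyloxy)phenyl]cyclobutyl}propanoate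
Conditions: TESCl, imidazole, CH2Cl2, 0 °C
Reagents that add atoms: chlorotriethylsilane, CC[Si](Cl)(CC)CC
Why: Silylation of a primary alcohol under mild conditions, which blocks retro-aldol loss of the one-carbon arm in the next step.

Step 13
Reactants: 19 4-hydroxycinnamic acid
Product: 21 (E)-3-[4-(triisopropylsilyloxy)phenyl]prop-2-enoic acid, via triisopropylsilyl ester 20 (not isolated)
Conditions: TIPSCl (2.2 equiv), imidazole, DMF, rt; then K2CO3, MeOH–H2O, rt
Reagents that add atoms: chlorotriisopropylsilane, CC(C)[Si](Cl)(C(C)C)C(C)C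
Why: Double silylation followed by selective hydrolysis of the much more labile silyl ester; the aryl silyl ether should stay.

Step 14
Reactants: 21 silyloxycinnamic acid from step 13
Product: 22 (E)-1-bromo-2-[4-(triisopropylsilyloxy)phenyl]ethene
Conditions: NBS, Et3N (10 mol%), CH2Cl2, rt
Reagents that add atoms: N-bromosuccinimide, O=C1CCC(=O)N1Br
Why: Catalytic Hunsdiecker-type bromodecarboxylation of an electron-rich cinnamate: bromination at the α-carbon gives a benzylic cation or β-lactone that loses the carboxyl group, and the E-bromide is expected because the aryl-stabilised intermediate equilibrates before elimination.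

Step 15
Reactants: 22 (E)-styryl bromide from step 14; 18 cyclobutanone from step 12
Product: 26 (1S,6R,7R,8S)-5,5-dimethoxy-8-[(triethylsilyloxy)methyl]-7-[4-(triisopropylsilyloxy)phenyl]-1-{(E)-2-[4-(triisopropylsilyloxy)phenyl]ethenyl}-2-oxabicyclo[4.2.0]octan-3-one, via styryllithium 23 (not isolated), via styrylcerium dichloride 24 (not isolated), via cerium alkoxide 25 (not isolated)
Conditions: t-BuLi (2 equiv per 22), Et2O, −78 °C; CeCl3, THF, −78 °C; 18, −78 °C to rt; aq. NH4Cl
Reagents that add atoms: none
Why: Bromine–lithium exchange with two equivalents of t-BuLi gives styryllithium 23 with retention of the E geometry, and transmetallation to CeCl3 gives the weakly basic, oxophilic organocerium 24, the standard reagent class for 1,2-addition to enolisable strained ketones. Ketone 18 should therefore be attacked at the carbonyl carbon rather than deprotonated at C6 or C8, and in preference to the less electrophilic methyl ester. The new stereocentre C1 is set by the substrate: the ketal chain on C6 and the aryl group on C7 stand on the same face of the puckered ring, and chelation of cerium between the carbonyl oxygen and a ketal methoxy group should shield that face further, so the styryl group enters from the face that carries only the small triethylsilyloxymethyl arm. The oxygen of alkoxide 25 is then cis to the C6 chain, and on warming it attacks the methyl ester in a 6-exo-trig acyl substitution that forms O2–C3, closes the six-membered lactone and expels methoxide. The closest known reaction type is alkenylcerium addition to a substituted cyclobutanone anti to its ring substituents, followed by lactonisation of the alkoxide onto a cis ester. The step needs facial selectivity and chemoselectivity: the first is reinforced because only the wanted alkoxide can reach the ester, so a C1 epimer would remain a separable hydroxy ester, and the second is secured by the C5 ketal, which removes the 1,3-dicarbonyl acidity at C6 and so preserves the cis C6/C7 relation. Acylation in the same flask also removes the 1-alkenylcyclobutoxide before it can undergo anion-accelerated ring expansion or opening.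

Step 16
Reactants: 26 ketal lactone from step 15
Product: 28 8-(hydroxymethyl)-5-methoxy-7-[4-(triisopropylsilyloxy)phenyl]-1-{(E)-2-[4-(triisopropylsilyloxy)phenyl]ethenyl}-2-oxabicyclo[4.2.0]oct-4-en-3-one (ring configuration as in 26), via hydroxy ketal lactone 27 (not isolated)
Conditions: PPTS, MeOH, rt; then PPTS, PhMe, 4 Å MS, 70 °C
Reagents that add atoms: none
Why: Mild acid in methanol cleaves the primary triethylsilyl ether and leaves the aryl triisopropylsilyl ethers; after solvent exchange the same acid ionises the ketal, and loss of the C4 proton gives the conjugated enol ether (acid-catalysed ketal to enol ether elimination), the direction toward C6 being disfavoured because it would give an unconjugated alkylidenecyclobutane.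

Step 17
Reactants: 28 hydroxy enol ether lactone from step 16
Product: 29 5-methoxy-3-oxo-7-[4-(triisopropylsilyloxy)phenyl]-1-{(E)-2-[4-(triisopropylsilyloxy)phenyl]ethenyl}-2-oxabicyclo[4.2.0]oct-4-ene-8-carbaldehyde (ring configuration as in 26)
Conditions: Dess–Martin periodinane, NaHCO3, CH2Cl2, 0 °C; used crude
Reagents that add atoms: none
Why: Dess–Martin oxidation is non-basic, which matters because the aldehyde is β-acyloxy and α-acidic and would lose the lactone carboxylate by E1cB elimination under base.

Step 18
Reactants: 30 2,2,6-trimethyl-4H-1,3-dioxin-4-one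
Product: 32 [(2,2-dimethyl-6-methylidene-6H-1,3-dioxin-4-yl)oxy]trimethylsilane, via lithium dienolate 31 (not isolated)
Conditions: LDA, THF, −78 °C; TMSCl
Reagents that add atoms: chlorotrimethylsilane, C[Si](C)(C)Cl
Why: γ-Deprotonation of the vinylogous ester and O-silylation of the dienolate, the standard preparation of this acetoacetate dianion equivalent.

Step 19
Reactants: 29 aldehyde from step 17; 32 silyl dienol ether from step 18
Product: 33 8-[2-(2,2-dimethyl-4-oxo-4H-1,3-dioxin-6-yl)-1-hydroxyethyl]-5-methoxy-7-[4-(triisopropylsilyloxy)phenyl]-1-{(E)-2-[4-(triisopropylsilyloxy)phenyl]ethenyl}-2-oxabicyclo[4.2.0]oct-4-en-3-one (ring configuration as in 26; carbinol epimers, both carried on)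
Conditions: BF3·OEt2, CH2Cl2, −78 °C
Reagents that add atoms: none
Why: Vinylogous Mukaiyama aldol: the γ-carbon of the dienol ether adds to the Lewis-acid-activated aldehyde at −78 °C with no base present, so C8 is not deprotonated; the new carbinol centre is removed in the next step.

Step 20
Reactants: 33 aldol adduct from step 19
Product: 34 8-[(2,2-dimethyl-4-oxo-4H-1,3-dioxin-6-yl)acetyl]-5-methoxy-7-[4-(triisopropylsilyloxy)phenyl]-1-{(E)-2-[4-(triisopropylsilyloxy)phenyl]ethenyl}-2-oxabicyclo[4.2.0]oct-4-en-3-one (ring configuration as in 26)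
Conditions: Dess–Martin periodinane, NaHCO3, CH2Cl2, 0 °C to rt
Reagents that add atoms: none
Why: Dess–Martin oxidation of the secondary alcohol to the ketone under non-basic conditions; the acidic CH2 between ketone and dioxinone, not C8, takes up any enolisation.

Step 21
Reactants: 34 keto dioxinone from step 20
Product: 37 (1R,6S,7S,8S)-5-methoxy-8-(4-methoxy-2-oxo-2H-pyran-6-yl)-7-[4-(triisopropylsilyloxy)phenyl]-1-{(E)-2-[4-(triisopropylsilyloxy)phenyl]ethenyl}-2-oxabicyclo[4.2.0]oct-4-en-3-one, via acylketene 35 (not isolated), via hydroxypyranone 36 (not isolated)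
Conditions: PhMe, 100 °C; then Me2SO4, K2CO3, acetone, rt
Reagents that add atoms: dimethyl sulfate, COS(=O)(=O)OC
Why: Thermal retro-[4+2] of the dioxinone releases acetone and acylketene 35, which is trapped by the enol oxygen of the neighbouring ketone to give the 4-hydroxy-2-pyranone 36; its acidic vinylogous acid is then methylated on the 4-oxygen by dimethyl sulfate and carbonate, conditions under which the aryl silyl ethers and C8–H should be untouched.

Step 22
Reactants: 37 bis-silyl ether from step 21
Product: 38 (1R,6S,7S,8S)-7-(4-hydroxyphenyl)-1-[(E)-2-(4-hydroxyphenyl)ethenyl]-5-methoxy-8-(4-methoxy-2-oxo-2H-pyran-6-yl)-2-oxabicyclo[4.2.0]oct-4-en-3-one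
Conditions: TBAF, AcOH (1:1), THF, 0 °C
Reagents that add atoms: none
Why: Fluoride cleavage of the aryl silyl ethers; the acetic acid buffer keeps the phenols protonated, so that no phenoxide can expel the C1 carboxylate as an extended quinone methide.

## Compound list

1 | 4-iodophenol | Oc1ccc(I)cc1 | starting material
2 | (4-iodophenoxy)triisopropylsilane | CC(C)[Si](Oc1ccc(I)cc1)(C(C)C)C(C)C | intermediate
3 | bis(trimethylsilyl)acetylene | C[Si](C)(C)C#C[Si](C)(C)C | starting material
4 | methyl 3-chloro-3-oxopropanoate | COC(=O)CC(=O)Cl | starting material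
5 | methyl 3-oxo-5-(trimethylsilyl)pent-4-ynoate | COC(=O)CC(=O)C#C[Si](C)(C)C | intermediate
6 | methyl 3,3-dimethoxy-5-(trimethylsilyl)pent-4-ynoate | COC(=O)CC(OC)(OC)C#C[Si](C)(C)C | intermediate
7 | methyl 3,3-dimethoxypent-4-ynoate | COC(=O)CC(OC)(OC)C#C | intermediate
8 | methyl 3,3-dimethoxy-5-[4-(triisopropylsilyloxy)phenyl]pent-4-ynoate | COC(=O)CC(OC)(OC)C#Cc1ccc(O[Si](C(C)C)(C(C)C)C(C)C)cc1 | intermediate
9 | trichloroacetyl chloride | O=C(Cl)C(Cl)(Cl)Cl | starting material
10 | dichloroketene | O=C=C(Cl)Cl | intermediate (not isolated)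
11 | methyl 3-{3,3-dichloro-4-oxo-2-[4-(triisopropylsilyloxy)phenyl]cyclobut-1-en-1-yl}-3,3-dimethoxypropanoate | COC(=O)CC(OC)(OC)C1=C(c2ccc(O[Si](C(C)C)(C(C)C)C(C)C)cc2)C(Cl)(Cl)C1=O | intermediate
12 | methyl 3,3-dimethoxy-3-{4-oxo-2-[4-(triisopropylsilyloxy)phenyl]cyclobut-1-en-1-yl}propanoate | COC(=O)CC(OC)(OC)C1=C(c2ccc(O[Si](C(C)C)(C(C)C)C(C)C)cc2)CC1=O | intermediate
13 | methyl 3-{(4R)-4-hydroxy-2-[4-(triisopropylsilyloxy)phenyl]cyclobut-1-en-1-yl}-3,3-dimethoxypropanoate | COC(=O)CC(OC)(OC)C1=C(c2ccc(O[Si](C(C)C)(C(C)C)C(C)C)cc2)C[C@H]1O | intermediate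
14 | methyl 3-{(1R,2R,4R)-2-hydroxy-4-[4-(triisopropylsilyloxy)phenyl]cyclobutyl}-3,3-dimethoxypropanoate | O[C@H]1[C@H](C(OC)(OC)CC(=O)OC)[C@H](c2ccc(O[Si](C(C)C)(C(C)C)C(C)C)cc2)C1 | intermediate
15 | methyl 3,3-dimethoxy-3-{(1R,2R)-4-oxo-2-[4-(triisopropylsilyloxy)phenyl]cyclobutyl}propanoate | O=C1[C@H](C(OC)(OC)CC(=O)OC)[C@H](c2ccc(O[Si](C(C)C)(C(C)C)C(C)C)cc2)C1 | intermediate
16 | lithium enolate of 15 toward the ring CH2 (C1=C8) | [Li]OC=1[C@H](C(OC)(OC)CC(=O)OC)[C@H](c2ccc(O[Si](C(C)C)(C(C)C)C(C)C)cc2)C=1 | intermediate (not isolated)
17 | methyl 3-{(1R,2R,3S)-3-(hydroxymethyl)-4-oxo-2-[4-(triisopropylsilyloxy)phenyl]cyclobutyl}-3,3-dimethoxypropanoate | O=C1[C@H](C(OC)(OC)CC(=O)OC)[C@H](c2ccc(O[Si](C(C)C)(C(C)C)C(C)C)cc2)[C@H]1CO | intermediate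
18 | methyl 3,3-dimethoxy-3-{(1R,2R,3S)-4-oxo-3-[(triethylsilyloxy)methyl]-2-[4-(triisopropylsilyloxy)phenyl]cyclobutyl}propanoate | O=C1[C@H](C(OC)(OC)CC(=O)OC)[C@H](c2ccc(O[Si](C(C)C)(C(C)C)C(C)C)cc2)[C@H]1CO[Si](CC)(CC)CC | intermediate
19 | 4-hydroxycinnamic acid | O=C(O)/C=C/c1ccc(O)cc1 | starting material
20 | triisopropylsilyl (E)-3-[4-(triisopropylsilyloxy)phenyl]prop-2-enoate | CC(C)[Si](OC(=O)/C=C/c1ccc(O[Si](C(C)C)(C(C)C)C(C)C)cc1)(C(C)C)C(C)C | intermediate (not isolated)
21 | (E)-3-[4-(triisopropylsilyloxy)phenyl]prop-2-enoic acid | O=C(O)/C=C/c1ccc(O[Si](C(C)C)(C(C)C)C(C)C)cc1 | intermediate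
22 | (E)-1-bromo-2-[4-(triisopropylsilyloxy)phenyl]ethene | Br/C=C/c1ccc(O[Si](C(C)C)(C(C)C)C(C)C)cc1 | intermediate
23 | (E)-2-[4-(triisopropylsilyloxy)phenyl]ethenyllithium | [Li]/C=C/c1ccc(O[Si](C(C)C)(C(C)C)C(C)C)cc1 | intermediate (not isolated)
24 | dichloro{(E)-2-[4-(triisopropylsilyloxy)phenyl]ethenyl}cerium | Cl[Ce](Cl)/C=C/c1ccc(O[Si](C(C)C)(C(C)C)C(C)C)cc1 | intermediate (not isolated)
25 | dichlorocerium alkoxide of the tertiary cyclobutanol from 18 and 24 (oxygen cis to the ketal ester chain and the aryl group) | Cl[Ce](Cl)O[C@]1(/C=C/c2ccc(O[Si](C(C)C)(C(C)C)C(C)C)cc2)[C@H](C(OC)(OC)CC(=O)OC)[C@H](c2ccc(O[Si](C(C)C)(C(C)C)C(C)C)cc2)[C@H]1CO[Si](CC)(CC)CC | intermediate (not isolated)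
26 | (1S,6R,7R,8S)-5,5-dimethoxy-8-[(triethylsilyloxy)methyl]-7-[4-(triisopropylsilyloxy)phenyl]-1-{(E)-2-[4-(triisopropylsilyloxy)phenyl]ethenyl}-2-oxabicyclo[4.2.0]octan-3-one | COC1(OC)CC(=O)O[C@]2(/C=C/c3ccc(O[Si](C(C)C)(C(C)C)C(C)C)cc3)[C@H]1[C@H](c1ccc(O[Si](C(C)C)(C(C)C)C(C)C)cc1)[C@H]2CO[Si](CC)(CC)CC | intermediate
27 | 8-(hydroxymethyl)-5,5-dimethoxy analogue of 26 (triethylsilyl group removed) | COC1(OC)CC(=O)O[C@]2(/C=C/c3ccc(O[Si](C(C)C)(C(C)C)C(C)C)cc3)[C@H]1[C@H](c1ccc(O[Si](C(C)C)(C(C)C)C(C)C)cc1)[C@H]2CO | intermediate (not isolated)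
28 | 8-(hydroxymethyl)-5-methoxy-7-[4-(triisopropylsilyloxy)phenyl]-1-{(E)-2-[4-(triisopropylsilyloxy)phenyl]ethenyl}-2-oxabicyclo[4.2.0]oct-4-en-3-one | COC1=CC(=O)O[C@]2(/C=C/c3ccc(O[Si](C(C)C)(C(C)C)C(C)C)cc3)[C@H]1[C@H](c1ccc(O[Si](C(C)C)(C(C)C)C(C)C)cc1)[C@H]2CO | intermediate
29 | 5-methoxy-3-oxo-7-[4-(triisopropylsilyloxy)phenyl]-1-{(E)-2-[4-(triisopropylsilyloxy)phenyl]ethenyl}-2-oxabicyclo[4.2.0]oct-4-ene-8-carbaldehyde | COC1=CC(=O)O[C@]2(/C=C/c3ccc(O[Si](C(C)C)(C(C)C)C(C)C)cc3)[C@H]1[C@H](c1ccc(O[Si](C(C)C)(C(C)C)C(C)C)cc1)[C@H]2C=O | intermediate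
30 | 2,2,6-trimethyl-4H-1,3-dioxin-4-one | CC1=CC(=O)OC(C)(C)O1 | starting material
31 | lithium dienolate of 30 | [Li]OC1=CC(=C)OC(C)(C)O1 | intermediate (not isolated)
32 | [(2,2-dimethyl-6-methylidene-6H-1,3-dioxin-4-yl)oxy]trimethylsilane | C=C1C=C(O[Si](C)(C)C)OC(C)(C)O1 | intermediate
33 | 8-[2-(2,2-dimethyl-4-oxo-4H-1,3-dioxin-6-yl)-1-hydroxyethyl] analogue of 28 | COC1=CC(=O)O[C@]2(/C=C/c3ccc(O[Si](C(C)C)(C(C)C)C(C)C)cc3)[C@H]1[C@H](c1ccc(O[Si](C(C)C)(C(C)C)C(C)C)cc1)[C@H]2C(O)CC1=CC(=O)OC(C)(C)O1 | intermediate
34 | 8-[(2,2-dimethyl-4-oxo-4H-1,3-dioxin-6-yl)acetyl] analogue of 28 | COC1=CC(=O)O[C@]2(/C=C/c3ccc(O[Si](C(C)C)(C(C)C)C(C)C)cc3)[C@H]1[C@H](c1ccc(O[Si](C(C)C)(C(C)C)C(C)C)cc1)[C@H]2C(=O)CC1=CC(=O)OC(C)(C)O1 | intermediate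
35 | acylketene from 34 (C8–CO–CH2–CO–CH=C=O) | COC1=CC(=O)O[C@]2(/C=C/c3ccc(O[Si](C(C)C)(C(C)C)C(C)C)cc3)[C@H]1[C@H](c1ccc(O[Si](C(C)C)(C(C)C)C(C)C)cc1)[C@H]2C(=O)CC(=O)C=C=O | intermediate (not isolated)
36 | 8-(4-hydroxy-2-oxo-2H-pyran-6-yl) analogue of 37 | COC1=CC(=O)O[C@]2(/C=C/c3ccc(O[Si](C(C)C)(C(C)C)C(C)C)cc3)[C@H]1[C@H](c1ccc(O[Si](C(C)C)(C(C)C)C(C)C)cc1)[C@H]2c1cc(O)cc(=O)o1 | intermediate (not isolated)
37 | (1R,6S,7S,8S)-5-methoxy-8-(4-methoxy-2-oxo-2H-pyran-6-yl)-7-[4-(triisopropylsilyloxy)phenyl]-1-{(E)-2-[4-(triisopropylsilyloxy)phenyl]ethenyl}-2-oxabicyclo[4.2.0]oct-4-en-3-one | COC1=CC(=O)O[C@]2(/C=C/c3ccc(O[Si](C(C)C)(C(C)C)C(C)C)cc3)[C@H]1[C@H](c1ccc(O[Si](C(C)C)(C(C)C)C(C)C)cc1)[C@H]2c1cc(OC)cc(=O)o1 | intermediate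
38 | (1R,6S,7S,8S)-7-(4-hydroxyphenyl)-1-[(E)-2-(4-hydroxyphenyl)ethenyl]-5-methoxy-8-(4-methoxy-2-oxo-2H-pyran-6-yl)-2-oxabicyclo[4.2.0]oct-4-en-3-one | COC1=CC(=O)O[C@]2(/C=C/c3ccc(O)cc3)[C@H]1[C@H](c1ccc(O)cc1)[C@H]2c1cc(OC)cc(=O)o1 | target

## Step count and least certain steps

Total: 22 steps. Longest linear sequence: 18 steps (steps 2 to 12, 15 to 17 and 19 to 22).

**Step 15 (key step).** The bulky alkenyl reagent may enolise the ketone instead of adding to it, add with poor facial selectivity, or attack the freshly formed lactone while excess reagent is still present. Fallback: from ketone 18, vinylcerium dichloride (from vinylmagnesium bromide and CeCl3) is added; this much smaller reagent should give, after the same alkoxide lactonisation, the 1-vinyl lactone F1. An E-selective cross-metathesis with 4-(triisopropylsilyloxy)styrene F2 then installs the aryl end, using the second-generation Hoveyda–Grubbs catalyst in CH2Cl2 at 40 °C. F2 is made from iodide 2 by Suzuki–Miyaura coupling with potassium vinyltrifluoroborate (PdCl2(dppf), Et3N, n-PrOH). The sequence comes back to the route at lactone 26.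

**Step 3.** The ketal may lose methanol under the acid and drift to the conjugated 3-methoxy enynoate, or ketalisation may stall at that enol ether. Fallback: from bis(trimethylsilyl)acetylene 3, one silyl group is cleaved with MeLi and the lithium acetylide is combined with BF3·OEt2 and tetramethyl orthocarbonate to give the alkynyl orthoester F3. A TMSOTf-catalysed addition of 1-(tert-butyldimethylsilyloxy)-1-methoxyethene to the derived dimethoxycarbenium ion (Mukaiyama-type, aprotic, −78 °C) then forms the C4–C5 bond and gives ketal 6 directly, without ever passing through the ketone.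

**Step 6.** Cycloaddition may be slow because the propargylic ketal withdraws electron density, so that ketene oligomerisation wins; zinc dichloride may also ionise the ketal. Fallback: from alkyne 8, the keteniminium triflate generated from N,N-dimethylacetamide, Tf2O and 2,4,6-collidine is added with the same regiochemistry to give the cyclobuteniminium salt F4. Hydrolysis with aqueous NaHCO3 gives cyclobutenone 12 directly, so step 7 is no longer needed.

**Step 11.** Deprotonation may occur on the C6 side, followed by β-loss of methoxide, and the lithium aldolate may undergo retro-aldol cleavage, dehydration to the α-methylene ketone or further addition of formaldehyde. Fallback: from ketone 15, the kinetic enolate is trapped with TMSCl present during deprotonation to give the silyl enol ether F5, whose regiochemical purity can be checked. A Lewis-acid hydroxymethylation with aqueous formaldehyde and Yb(OTf)3 in THF then gives alcohol 17 without a basic aldolate.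

**Step 21.** At 100 °C the acidic hydroxypyranone may promote ionisation of the C1–O2 bond; methylation may occur on the carbonyl oxygen and give the isomeric 2-methoxy-4-pyranone; a phenol may be methylated after adventitious desilylation. Fallback: from aldehyde 29, a vinylogous Mukaiyama aldol with 1,3-dimethoxy-1-(trimethylsilyloxy)buta-1,3-diene (BF3·OEt2, −78 °C) gives the δ-hydroxy-β-methoxy enoate F6. This is oxidised at once with Dess–Martin periodinane to the δ-keto ester F7. Cyclisation of the ketone enol onto the ester with loss of methanol (PPTS, PhMe, 60 °C) gives methoxypyranone 37, so the methoxy group is in place before the ring closes and no thermolysis is needed.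

## Further compounds

F1 | step 15 | 1-ethenyl-5,5-dimethoxy-8-[(triethylsilyloxy)methyl]-7-[4-(triisopropylsilyloxy)phenyl]-2-oxabicyclo[4.2.0]octan-3-one (ring configuration as in 26) | COC1(OC)CC(=O)O[C@]2(C=C)[C@H]1[C@H](c1ccc(O[Si](C(C)C)(C(C)C)C(C)C)cc1)[C@H]2CO[Si](CC)(CC)CC
F2 | step 15 | 4-(triisopropylsilyloxy)styrene | C=Cc1ccc(O[Si](C(C)C)(C(C)C)C(C)C)cc1
F3 | step 3 | 3,3,3-trimethoxy-1-(trimethylsilyl)prop-1-yne | COC(OC)(OC)C#C[Si](C)(C)C
F4 | step 6 | N,N-dimethyl cyclobuteniminium triflate corresponding to 12 (C=N+Me2 in place of C=O) | C[N+](C)=C1CC(c2ccc(O[Si](C(C)C)(C(C)C)C(C)C)cc2)=C1C(OC)(OC)CC(=O)OC.[O-]S(=O)(=O)C(F)(F)F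
F5 | step 11 | trimethylsilyl enol ether of 15 toward the ring CH2 | C[Si](C)(C)OC=1[C@H](C(OC)(OC)CC(=O)OC)[C@H](c2ccc(O[Si](C(C)C)(C(C)C)C(C)C)cc2)C=1
F6 | step 21 | methyl (E)-5-hydroxy-3-methoxypent-2-enoate carrying the bicyclic lactone of 29 at C5 | COC1=CC(=O)O[C@]2(/C=C/c3ccc(O[Si](C(C)C)(C(C)C)C(C)C)cc3)[C@H]1[C@H](c1ccc(O[Si](C(C)C)(C(C)C)C(C)C)cc1)[C@H]2C(O)C/C(OC)=C\C(=O)OC
F7 | step 21 | methyl (E)-3-methoxy-5-oxopent-2-enoate carrying the bicyclic lactone of 29 at C5 | COC1=CC(=O)O[C@]2(/C=C/c3ccc(O[Si](C(C)C)(C(C)C)C(C)C)cc3)[C@H]1[C@H](c1ccc(O[Si](C(C)C)(C(C)C)C(C)C)cc1)[C@H]2C(=O)C/C(OC)=C\C(=O)OC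
A1 | alternative 1 | methyl 4-[4-(tert-butyldimethylsilyloxy)phenyl]-6-[(tert-butyldimethylsilyloxy)methyl]-2-oxo-2H-pyran-5-carboxylate | COC(=O)c1c(-c2ccc(O[Si](C)(C)C(C)(C)C)cc2)cc(=O)oc1CO[Si](C)(C)C(C)(C)C
A2 | alternative 1 | methyl 5-[4-(tert-butyldimethylsilyloxy)phenyl]-1-[(tert-butyldimethylsilyloxy)methyl]-3-oxo-2-oxabicyclo[2.2.0]hex-5-ene-6-carboxylate | O=C1O[C@@]2(CO[Si](C)(C)C(C)(C)C)C(C(=O)OC)=C(c3ccc(O[Si](C)(C)C(C)(C)C)cc3)[C@@H]12
A3 | alternative 2 | 1-(trans-2,5-dimethylpyrrolidin-1-yl)-3-(triisopropylsilyloxy)propan-1-one (hand of the pyrrolidine not drawn) | O=C(CCO[Si](C(C)C)(C(C)C)C(C)C)N1C(C)CCC1C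
A4 | alternative 2 | 4-[(Z)-3-(tert-butyldimethylsilyloxy)prop-1-en-1-yl]phenyl 2,2-dimethylpropanoate | CC(C)(C)C(=O)Oc1ccc(/C=C\CO[Si](C)(C)C(C)(C)C)cc1
A5 | alternative 2 | 4-{2-[(tert-butyldimethylsilyloxy)methyl]-3-oxo-4-[(triisopropylsilyloxy)methyl]cyclobutyl}phenyl 2,2-dimethylpropanoate (C6 arm cis, C8 arm trans to the aryl) | O=C1[C@H](CO[Si](C)(C)C(C)(C)C)[C@H](c2ccc(OC(=O)C(C)(C)C)cc2)[C@H]1CO[Si](C(C)C)(C(C)C)C(C)C
A6 | alternative 3 | 3-tert-butyl 5-methyl 4-acetoxy-2-[4-(tert-butyldimethylsilyloxy)phenyl]-4-{(E)-2-[4-(tert-butyldimethylsilyloxy)phenyl]ethenyl}pyrrolidine-3,5-dicarboxylate | CC(=O)O[C@]1(/C=C/c2ccc(O[Si](C)(C)C(C)(C)C)cc2)[C@H](C(=O)OC)N[C@H](c2ccc(O[Si](C)(C)C(C)(C)C)cc2)[C@H]1C(=O)OC(C)(C)C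
A7 | alternative 3 | 1-tert-butyl 3-methyl 2-acetoxy-4-[4-(tert-butyldimethylsilyloxy)phenyl]-2-{(E)-2-[4-(tert-butyldimethylsilyloxy)phenyl]ethenyl}cyclobutane-1,3-dicarboxylate | CC(=O)O[C@]1(/C=C/c2ccc(O[Si](C)(C)C(C)(C)C)cc2)[C@H](C(=O)OC)[C@H](c2ccc(O[Si](C)(C)C(C)(C)C)cc2)[C@H]1C(=O)OC(C)(C)C
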